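## Structural features

The target 21 is a biflavonoid. A 5,7-dihydroxy-2-(4-hydroxyphenyl)chroman-4-one (ring A = phloroglucinol ring, ring B = 4-hydroxyphenyl group, ring C = pyranone; atoms O1 to C8a) is joined twice to a 5'-hydroxy-2'-(4-hydroxyphenyl)chroman (ring D = benzene ring, ring E = dihydropyran, ring G = 4-hydroxyphenyl group; primed atoms), through C3–C8' and through C2–O7'. These two links create a 2,3-dihydrofuran (ring F: C2, C3, C8', C7', O7') that is annulated to ring D and fused to ring C across C2–C3. C2 is a fully substituted ketal carbon (O1, O7', ring B, C3) and its neighbour C3 is a methine α to the C4 ketone; the pair is (2S,3S), which on this 5/6 junction means cis (H3 and ring B on the same face), while the third stereocentre, C2' (R), lies apart on ring E. The ketal is the fragile point: base can expel O1 or O7' from the C3 enolate (giving a 3-aroylbenzofuran or a 3-arylflavone), and acid can ionise C2 and lose H3 to the same aromatic isomers. The C2'–O1' benzylic ether and the electron-rich phenolic rings add sensitivity to hydrogenolysis and oxidants. The real difficulty is to build the congested ketal at exactly this oxidation level without aromatisation, to bond C3 to C8' and not to C6', and to relate the C2/C3 pair to the remote C2'. The feature exploited is that the carbon substituent at C8' and the oxygen O7' are ortho neighbours on ring D, the pattern a [3,3] shift of an O-aryl ene-hydroxylamine leaves behind, and that the one oxygen still missing at C2, O1, sits ortho to the C4 carbonyl on ring A within reach of a six-membered closure.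

## Logic of the disconnections

21 is traced back to 20 by replacing five O–H bonds by O–benzyl bonds and the C6'–H bond by C6'–Br. Benzyl is chosen because the last step must be neutral, and the bromine is the blocker of the key step that leaves under the same hydrogenolysis. The gain is a fully masked intermediate at which diastereomers can be separated. The demand is a hydrogenolysis that spares the C2'–O1' ether, the ketal and the ketone, with the hydrogen bromide buffered.

In 20 the bonds C3–C8', C2–O7' and C2–O1 are cut together, which opens rings F and C and leads to the open-chain 17. The cut is placed here because C8' and O7' are ortho on ring D and because C2 has the oxidation level of a ketone carbon: after the shift it is an N-acyl imine that can accept O7' and then O1. Two rings, three skeletal bonds and two adjacent stereocentres are exchanged for an acyclic β-keto oxime ether. The demands are that the shift goes to C8' (hence bromine at C6'), that the silyl ether oxygen O1 captures C2 before H3 is lost, and that 20 is separated from the second cis-fused diastereomer formed with it, since C2' cannot bias the face.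

17 is cut at C=N into 11 and 16. The cut is made at the only bond that forms by simple condensation, and it divides the molecule into two halves of similar size. The forward condensation must select the unhindered carbonyl of 16, and O1 must stay silylated so that it cannot close to a flavone with expulsion of the amine.

11 is cut at N–O7' to 10, because a phenol is far easier to carry through the chroman synthesis than an aryloxyamine. The gain is a stable phenol as the branch point. The demand is a clean electrophilic amination of a hindered phenoxide at oxygen.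

10 is cut at C2'–O1' to 9, which turns the ring E stereocentre into an acyclic benzylic carbinol that asymmetric ketone reduction can set. The closure must proceed with inversion and without ionisation of the carbinol.

9 goes back to 8 by two O–allyl bonds. Allyl is chosen because it can be removed under neutral conditions beside benzyl ethers, the aryl bromide and the ionisable carbinol. The forward step must not touch the C–Br bond.

8 is traced through 7 and 6 to 4 and 5: the carbinol C–H bond (enantioselective reduction), the two C–H bonds of the saturated chain (conjugate reduction) and the C=C bond (aldol condensation). This reduces the chroman half to an aldehyde and a methyl ketone. The reductions must leave the aryl bromide, benzyl ethers and allyl groups intact.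

4 goes back through 3 and 2 to 1 by the O–benzyl bond, the C–Br bond and two O–allyl bonds. The bromine is introduced here and not on the finished chroman, where electrophilic bromination would be expected at C8', the position the key step needs free. In 2 the chelated hydroxyl directs to its ortho carbon; once that hydroxyl is benzylated and the ring is closed through the other ortho oxygen, the halogen can only lie at C6'.

16 is cut at O–Si to 15, 15 at the central C–C bond to 13 and 14, and 13 at two O–benzyl bonds to 12. These are the standard cuts of a diaryl 1,3-diketone and lead straight to commercial materials. The demand is silylation at the phenol rather than at the enol of the diketone.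

## Other disconnections considered

Alternative 1: The cut runs through C4–C4a and O1–C8a: ring A is added last, as an aryne, to the carboxyl group of the flavan-fused 2-arylbenzofuran-3-carboxylic acid A1. In the forward step CsF releases the aryne from the silylaryl triflate A2. The carboxylate oxygen adds to the aryne carbon remote from the benzyloxy group, and the aryl anion takes the acyl group, giving the 3-(2-hydroxyaroyl)benzofuran A3 with the ring A pattern of the target.
- In favour: insertion of arynes into the C–O bond of carboxylic acids is an established reaction type, its regiochemistry is dictated by the alkoxy group, and the union is convergent. On precedent for the key step this alternative is better than the chosen plan.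
- Against: the key step closes no ring and sets no stereocentre. A3 is the aromatised, ring C-opened isomer, and the decisive step, addition of the new phenol to C2 to give the ketal A4, must dearomatise the furan under conditions that also drive the reverse elimination.
- Comparison: the chosen plan reaches the ketal oxidation level directly from an acyclic precursor, whereas this route passes through the very benzofuran that the chosen key step has to avoid. Alternative 1 has the safer C–C bond formation but the less certain ketalisation. On stereocontrol the two are equal (neither relates C2/C3 to C2'). On step count they are about equal, because A1 needs its own regiocontrolled benzofuran synthesis, which moves the C8'/C6' question rather than removing it.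

Alternative 2: The cut is O1–C2 alone, with C4 at the alcohol oxidation level. The (2-hydroxyaryl)(benzofuran-3-yl)carbinol A5 loses water under mild acid to an ortho-quinone methide of ring A conjugated with the furan C2=C3 bond, and oxa-6π closure gives the 2H-chromene ketal A6.
- In favour: this is the standard way to 2H-chromenes, it is unimolecular and mild, and re-aromatisation of ring A pays for the loss of furan aromaticity. On the driving force of ring C closure it is better placed than Alternative 1, and it stands on firmer precedent than the chosen key step.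
- Against: A6 is the cyclic ether of a flavylium pseudobase, so the acid that generates the quinone methide can also ionise C2–O7'. The C4 carbonyl and H3 are missing and must be added by hydroboration–oxidation and alcohol oxidation, under conditions a 2-aryloxy-2H-chromene may not tolerate.
- Comparison: the key step forms one bond and one ring against three bonds and two rings in the chosen plan, and A5 needs a benzofuran synthesis of its own. Mechanistically it is the more conservative. Stereochemically the two are equal (two C2 epimers, C3 following by cis fusion). In step economy it is poorer by the redox steps after the closure.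

Alternative 3: The cut is C3–C4 and C2–O1 in one operation. The quinoketene released from the benzodioxinone A8 adds its ketene carbon to C3 and its ring carbonyl oxygen to C2 of the flavan-fused 2-arylbenzofuran A7 and gives A4 directly.
- In favour: it is the most convergent, closes ring C with both bonds and both stereocentres at the correct oxidation level, and needs no bromine, so the end game is a plain debenzylation. Its polarity is right: C3 of a 2-arylbenzofuran is nucleophilic, and a cation at C2 is stabilised by O7' and ring B. On step economy and end game it is better than the chosen plan.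
- Against: quinoketenes are normally intercepted by heteroatom nucleophiles. Here the partner is a hindered, tetrasubstituted double bond inside an aromatic furan, the ketene could instead acylate the electron-rich C6', and the heat or light needed to unmask it acts on a product A4 that can lose O1 again to give A3.
- Comparison: cis fusion is secured in both plans (suprafacial addition here, the tether in the chosen plan) and the face relative to C2' is uncontrolled in both, so they are equal on stereochemistry. The chosen plan makes its C–C bond intramolecularly through a concerted shift at low temperature, which is mechanistically more secure than intermolecular capture of a fleeting ketene at a hindered carbon. It pays for this with the longer synthesis of 17 and the blocker.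

Key step: step 14

Assumption: bromination of 2 is taken to occur ortho to the chelated hydroxyl (C3), as is general for 2-hydroxy-4,6-dialkoxyaryl aldehydes and ketones; the position is to be confirmed by NOE on 4 before the material is carried on.

Remark: step 14 is expected to give 20 together with the second cis-fused diastereomer, (2S,3R,2'R), in which C2 and C3 are both inverted while C2' is unchanged; it is removed by chromatography at that stage and takes no further part in the route.

## Route

Step 1
Reactants: 1 2,4,6-trihydroxybenzaldehyde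
Product: 2 2-hydroxy-4,6-bis(prop-2-en-1-yloxy)benzaldehyde
Conditions: allyl bromide (2.1 equiv), K2CO3 (2.2 equiv), DMF, 0 °C → rt
Reagents that add atoms: allyl bromide, C=CCBr
Why: Williamson etherification; the hydroxyl hydrogen-bonded to the formyl group is the least nucleophilic, so the para and one ortho hydroxyl react and the chelated one is kept. Allyl is chosen because it can later be removed under neutral conditions beside benzyl ethers, an aryl bromide and an ionisable benzylic alcohol.

Step 2
Reactants: 2 2-hydroxy-4,6-bis(prop-2-en-1-yloxy)benzaldehyde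
Product: 3 3-bromo-2-hydroxy-4,6-bis(prop-2-en-1-yloxy)benzaldehyde
Conditions: NBS (1.0 equiv), MeCN, −10 → 0 °C
Reagents that add atoms: N-bromosuccinimide, O=C1CCC(=O)N1Br
Why: Electrophilic aromatic bromination directed by the free chelated hydroxyl to its ortho carbon; ionic substitution of the activated ring should be much faster than attack on the allyl double bonds. Installing the halogen at this stage is what later places it at C6' and leaves C8' free.

Step 3
Reactants: 3 3-bromo-2-hydroxy-4,6-bis(prop-2-en-1-yloxy)benzaldehyde
Product: 4 2-(benzyloxy)-3-bromo-4,6-bis(prop-2-en-1-yloxy)benzaldehyde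
Conditions: BnBr (1.3 equiv), K2CO3, DMF, 50 °C
Reagents that add atoms: benzyl bromide, BrCc1ccccc1
Why: Williamson etherification of the remaining hindered phenol under slightly forcing conditions; this oxygen, next to the bromine, becomes O5'.

Step 4
Reactants: 4 2-(benzyloxy)-3-bromo-4,6-bis(prop-2-en-1-yloxy)benzaldehyde; 5 4'-(benzyloxy)acetophenone
Product: 6 (E)-3-[2-(benzyloxy)-3-bromo-4,6-bis(prop-2-en-1-yloxy)phenyl]-1-[4-(benzyloxy)phenyl]prop-2-en-1-one
Conditions: KOH (aq.), EtOH–THF, rt
Reagents that add atoms: none
Why: Claisen–Schmidt condensation; the aldehyde has no α-hydrogen and the trans-enone is the thermodynamic product.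

Step 5
Reactants: 6 (E)-3-[2-(benzyloxy)-3-bromo-4,6-bis(prop-2-en-1-yloxy)phenyl]-1-[4-(benzyloxy)phenyl]prop-2-en-1-one
Product: 7 3-[2-(benzyloxy)-3-bromo-4,6-bis(prop-2-en-1-yloxy)phenyl]-1-[4-(benzyloxy)phenyl]propan-1-one
Conditions: Cu(OAc)2·H2O (5 mol%), 1,2-bis(diphenylphosphino)benzene (5 mol%), (EtO)2MeSiH (2 equiv), t-BuOH (2 equiv), toluene, rt
Reagents that add atoms: none
Why: Phosphine-ligated copper hydride conjugate reduction; hydride adds only to the β-carbon of the enone, so the aryl bromide, the benzyl ethers and the isolated allyl double bonds, none of which would survive catalytic hydrogenation, stay untouched.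

Step 6
Reactants: 7 3-[2-(benzyloxy)-3-bromo-4,6-bis(prop-2-en-1-yloxy)phenyl]-1-[4-(benzyloxy)phenyl]propan-1-one
Product: 8 (1S)-3-[2-(benzyloxy)-3-bromo-4,6-bis(prop-2-en-1-yloxy)phenyl]-1-[4-(benzyloxy)phenyl]propan-1-ol
Conditions: RuCl[(S,S)-TsDPEN](p-cymene) (1 mol%), HCO2H–Et3N (5:2), DMF, 30 °C
Reagents that add atoms: none
Why: Noyori–Ikariya asymmetric transfer hydrogenation of an aryl alkyl ketone; the (S,S)-catalyst delivers hydride to the face that gives the (S)-carbinol, and formic acid as the hydrogen source makes the reduction of this electron-rich ketone irreversible.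

Step 7
Reactants: 8 (1S)-3-[2-(benzyloxy)-3-bromo-4,6-bis(prop-2-en-1-yloxy)phenyl]-1-[4-(benzyloxy)phenyl]propan-1-ol
Product: 9 5-(benzyloxy)-4-bromo-6-[(3S)-3-[4-(benzyloxy)phenyl]-3-hydroxypropyl]benzene-1,3-diol
Conditions: Pd(PPh3)4 (5 mol%), morpholine (10 equiv), THF, rt, argon
Reagents that add atoms: none
Why: Palladium-catalysed allyl transfer from the two aryl allyl ethers to morpholine (Tsuji–Trost deallylation); the medium is neutral, so the ionisable 4-benzyloxybenzylic carbinol keeps its configuration, and oxidative addition of zerovalent palladium to the hindered aryl bromide should not compete at room temperature.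

Step 8
Reactants: 9 5-(benzyloxy)-4-bromo-6-[(3S)-3-[4-(benzyloxy)phenyl]-3-hydroxypropyl]benzene-1,3-diol
Product: 10 (2R)-5-(benzyloxy)-2-[4-(benzyloxy)phenyl]-6-bromo-3,4-dihydro-2H-chromen-7-ol
Conditions: PPh3 (1.5 equiv), DIAD (1.5 equiv, slow addition), toluene–THF (0.02 M), −20 → 0 °C
Reagents that add atoms: none
Why: Intramolecular Mitsunobu etherification; only the hydroxyl ortho to the side chain can reach the activated carbinol (six-membered closure), and SN2 displacement inverts the (S)-carbinol to (R) at C2'. The para hydroxyl cannot cyclise and is left free as O7'.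

Step 9
Reactants: 10 (2R)-5-(benzyloxy)-2-[4-(benzyloxy)phenyl]-6-bromo-3,4-dihydro-2H-chromen-7-ol
Product: 11 O-[(2R)-5-(benzyloxy)-2-[4-(benzyloxy)phenyl]-6-bromo-3,4-dihydro-2H-chromen-7-yl]hydroxylamine
Conditions: NaH (1.1 equiv), THF–DMF, 0 °C; then O-(2,4-dinitrophenyl)hydroxylamine (1.2 equiv), 0 °C → rt; used without storage
Reagents that add atoms: O-(2,4-dinitrophenyl)hydroxylamine, NOc1ccc(cc1[N+](=O)[O-])[N+](=O)[O-]
Why: Electrophilic amination of a phenoxide at oxygen, an established entry to electron-rich O-arylhydroxylamines; 2,4-dinitrophenoxide is the leaving group and C2' is not involved.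

Step 10
Reactants: 12 2',4',6'-trihydroxyacetophenone
Product: 13 1-[2,4-bis(benzyloxy)-6-hydroxyphenyl]ethan-1-one
Conditions: BnBr (2.05 equiv), K2CO3 (2.2 equiv), DMF, rt
Reagents that add atoms: benzyl bromide, BrCc1ccccc1
Why: Williamson etherification; as in step 1 the hydroxyl chelated to the carbonyl group is the one left free.

Step 11
Reactants: 13 1-[2,4-bis(benzyloxy)-6-hydroxyphenyl]ethan-1-one; 14 4-(benzyloxy)benzoyl chloride
Product: 15 1-[2,4-bis(benzyloxy)-6-hydroxyphenyl]-3-[4-(benzyloxy)phenyl]propane-1,3-dione
Conditions: LiN(SiMe3)2 (3.2 equiv), THF, −78 → −10 °C; then 14, −78 °C → rt; cold aq. NH4Cl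
Reagents that add atoms: none
Why: One-pot variant of the Baker–Venkataraman diketone synthesis: the lithium phenoxide–enolate dianion of the ortho-hydroxyacetophenone is aroylated at carbon, and the excess base keeps the product as its enolate, which prevents a second acylation.

Step 12
Reactants: 15 1-[2,4-bis(benzyloxy)-6-hydroxyphenyl]-3-[4-(benzyloxy)phenyl]propane-1,3-dione
Product: 16 1-[2,4-bis(benzyloxy)-6-(tert-butyldimethylsilyloxy)phenyl]-3-[4-(benzyloxy)phenyl]propane-1,3-dione
Conditions: TBSCl (1.3 equiv), imidazole (2.5 equiv), DMF, 0 °C → rt; aq. NH4Cl work-up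
Reagents that add atoms: tert-butyldimethylsilyl chloride, CC(C)(C)[Si](C)(C)Cl
Why: Silylation of the phenol; any silyl enol ether formed at the diketone is a vinylogous silyl ester and should hydrolyse on the aqueous work-up, whereas the aryl silyl ether persists. The silyl ether stops O1 from closing to a flavone and is the latent nucleophile of step 14.

Step 13
Reactants: 11 O-[(2R)-5-(benzyloxy)-2-[4-(benzyloxy)phenyl]-6-bromo-3,4-dihydro-2H-chromen-7-yl]hydroxylamine; 16 1-[2,4-bis(benzyloxy)-6-(tert-butyldimethylsilyloxy)phenyl]-3-[4-(benzyloxy)phenyl]propane-1,3-dione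
Product: 17 1-[2,4-bis(benzyloxy)-6-(tert-butyldimethylsilyloxy)phenyl]-3-[4-(benzyloxy)phenyl]-3-({[(2R)-5-(benzyloxy)-2-[4-(benzyloxy)phenyl]-6-bromo-3,4-dihydro-2H-chromen-7-yl]oxy}imino)propan-1-one (E isomer drawn; geometry immaterial)
Conditions: PPTS (0.1 equiv), 4 Å MS, CH2Cl2, rt → 35 °C
Reagents that add atoms: none
Why: Oxime ether formation at the unhindered 4-benzyloxyphenyl ketone; the other carbonyl is shielded by two ortho substituents, and an O-substituted hydroxylamine cannot go on to an isoxazole. The weak acid is enough for condensation but not for the acid-induced rearrangement of the product.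

Step 14
Reactants: 17 O-[(2R)-5-(benzyloxy)-2-[4-(benzyloxy)phenyl]-6-bromochroman-7-yl] oxime ether of 16 at the 4-benzyloxyphenyl ketone
Product: 20 (2R,3S,2'R)-6'-bromo penta-O-benzyl ether of the target, via N-trifluoroacetyl ene-hydroxylamine 18 (not isolated), via trifluoroacetamido dihydrobenzofuran aminal 19 (not isolated)
Conditions: TFAA (1.5 equiv), CH2Cl2, 4 Å MS, −40 → 0 °C; then TMSOTf (0.2 equiv), −40 °C; cold pH 7 phosphate buffer; chromatography
Reagents that add atoms: none
Why: Proposed new method: trifluoroacetylation of the oxime nitrogen of 17 and loss of the doubly activated C3 proton should give 18, whose weakened N–O bond allows a [3,3] shift that joins C3 to C8', the only unsubstituted ortho carbon of ring D because C6' carries bromine; re-aromatisation leaves the O7' phenol beside an N-trifluoroacetyl ketimine. The closest known reaction type is the acylation-triggered rearrangement of O-aryl oxime ethers to 2-acylamino-2,3-dihydrobenzofurans and benzofurans, the oxygen counterpart of the Fischer indole synthesis; new here is the diversion of the aminal to a ketal by a second oxygen. Ring F closes by 5-exo-trig addition of the O7' hydroxyl to the C=N bond, giving 19. Silyl activation of the amide (or the trifluoroacetic acid already present) should ionise 19 to the C2 oxocarbenium ion, stabilised by O7' and ring B, and ring C closes by 6-exo-trig attack of the silyl ether oxygen O1, the silyl group passing to the departing trifluoroacetamide. C2 and C3 arise together and their relative configuration is fixed by the tether: O1 is delivered from the aroyl group on C3, so H3 and ring B must be cis on the 5/6 junction, and C3 can adjust by enolisation. Nothing relates this pair to the remote C2', so both cis-fused diastereomers are expected and the (2S,3R,2'R) isomer is removed by chromatography or preparative HPLC; in 20 the atoms are arranged in space as in 21, C2 being labelled R only because the bromine raises the rank of O7' above O1. The step needs regioselectivity (secured by the C6' bromine), N-acylation rather than C-acylation (favoured by the oxime tautomer and base-free conditions) and capture before loss of H3 (favoured by the ortho placement of O1, low temperature and the absence of base).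

Step 15
Reactants: 20 (2R,3S,2'R)-6'-bromo penta-O-benzyl ether of the target
Product: 21 target, (2S,3S,2'R)-5,7-dihydroxy-2-(4-hydroxyphenyl)chroman-4-one bonded through C3–C8' and C2–O7' to (2'R)-5'-hydroxy-2'-(4-hydroxyphenyl)chroman
Conditions: H2 (1 atm), Pd/C (10 wt%), NaOAc (1.5 equiv), THF–MeOH, rt
Reagents that add atoms: none
Why: Hydrogenolysis of five aryl benzyl ethers together with hydrodebromination of the aryl bromide; sodium acetate takes up the hydrogen bromide so that the medium stays near neutral for the ketal. No stereocentre is touched (the C2 label returns from R to S only because the bromine is gone); the C2'–O1' ether and the chelated ketone are expected to survive under these mild conditions, as they do in debenzylations of flavans and flavanones.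

## Compound list

1 | 2,4,6-trihydroxybenzaldehyde | O=Cc1c(O)cc(O)cc1O | starting material
2 | 2-hydroxy-4,6-bis(prop-2-en-1-yloxy)benzaldehyde | O=Cc1c(O)cc(OCC=C)cc1OCC=C | intermediate
3 | 3-bromo-2-hydroxy-4,6-bis(prop-2-en-1-yloxy)benzaldehyde | O=Cc1c(O)c(Br)c(OCC=C)cc1OCC=C | intermediate
4 | 2-(benzyloxy)-3-bromo-4,6-bis(prop-2-en-1-yloxy)benzaldehyde | O=Cc1c(OCc6ccccc6)c(Br)c(OCC=C)cc1OCC=C | intermediate
5 | 4'-(benzyloxy)acetophenone | CC(=O)c1ccc(OCc2ccccc2)cc1 | starting material
6 | (E)-3-[2-(benzyloxy)-3-bromo-4,6-bis(prop-2-en-1-yloxy)phenyl]-1-[4-(benzyloxy)phenyl]prop-2-en-1-one | O=C(/C=C/c1c(OCc6ccccc6)c(Br)c(OCC=C)cc1OCC=C)c1ccc(OCc6ccccc6)cc1 | intermediate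
7 | 3-[2-(benzyloxy)-3-bromo-4,6-bis(prop-2-en-1-yloxy)phenyl]-1-[4-(benzyloxy)phenyl]propan-1-one | O=C(CCc1c(OCc6ccccc6)c(Br)c(OCC=C)cc1OCC=C)c1ccc(OCc6ccccc6)cc1 | intermediate
8 | (1S)-3-[2-(benzyloxy)-3-bromo-4,6-bis(prop-2-en-1-yloxy)phenyl]-1-[4-(benzyloxy)phenyl]propan-1-ol | O[C@@H](CCc1c(OCc6ccccc6)c(Br)c(OCC=C)cc1OCC=C)c1ccc(OCc6ccccc6)cc1 | intermediate
9 | 5-(benzyloxy)-4-bromo-6-[(3S)-3-[4-(benzyloxy)phenyl]-3-hydroxypropyl]benzene-1,3-diol | O[C@@H](CCc1c(OCc6ccccc6)c(Br)c(O)cc1O)c1ccc(OCc6ccccc6)cc1 | intermediate
10 | (2R)-5-(benzyloxy)-2-[4-(benzyloxy)phenyl]-6-bromo-3,4-dihydro-2H-chromen-7-ol | Oc1c(Br)c(OCc6ccccc6)c2c(c1)O[C@@H](c1ccc(OCc6ccccc6)cc1)CC2 | intermediate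
11 | O-[(2R)-5-(benzyloxy)-2-[4-(benzyloxy)phenyl]-6-bromo-3,4-dihydro-2H-chromen-7-yl]hydroxylamine | NOc1c(Br)c(OCc6ccccc6)c2c(c1)O[C@@H](c1ccc(OCc6ccccc6)cc1)CC2 | intermediate
12 | 2',4',6'-trihydroxyacetophenone | CC(=O)c1c(O)cc(O)cc1O | starting material
13 | 1-[2,4-bis(benzyloxy)-6-hydroxyphenyl]ethan-1-one | CC(=O)c1c(O)cc(OCc6ccccc6)cc1OCc6ccccc6 | intermediate
14 | 4-(benzyloxy)benzoyl chloride | O=C(Cl)c1ccc(OCc2ccccc2)cc1 | starting material
15 | 1-[2,4-bis(benzyloxy)-6-hydroxyphenyl]-3-[4-(benzyloxy)phenyl]propane-1,3-dione | O=C(CC(=O)c1ccc(OCc6ccccc6)cc1)c1c(O)cc(OCc6ccccc6)cc1OCc6ccccc6 | intermediate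
16 | 1-[2,4-bis(benzyloxy)-6-(tert-butyldimethylsilyloxy)phenyl]-3-[4-(benzyloxy)phenyl]propane-1,3-dione | O=C(CC(=O)c1ccc(OCc6ccccc6)cc1)c1c(O[Si](C)(C)C(C)(C)C)cc(OCc6ccccc6)cc1OCc6ccccc6 | intermediate
17 | O-[(2R)-5-(benzyloxy)-2-[4-(benzyloxy)phenyl]-6-bromochroman-7-yl] oxime ether of 16 at the 4-benzyloxyphenyl ketone | O=C(C/C(=N\Oc1c(Br)c(OCc6ccccc6)c2c(c1)O[C@@H](c1ccc(OCc6ccccc6)cc1)CC2)c1ccc(OCc6ccccc6)cc1)c1c(O[Si](C)(C)C(C)(C)C)cc(OCc6ccccc6)cc1OCc6ccccc6 | intermediate
18 | N-trifluoroacetyl ene-hydroxylamine (N-aryloxy-N-trifluoroacetyl enaminone; alkene geometry not defined; not isolated) | O=C(C=C(c1ccc(OCc6ccccc6)cc1)N(C(=O)C(F)(F)F)Oc1c(Br)c(OCc6ccccc6)c2c(c1)O[C@@H](c1ccc(OCc6ccccc6)cc1)CC2)c1c(O[Si](C)(C)C(C)(C)C)cc(OCc6ccccc6)cc1OCc6ccccc6 | intermediate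
19 | 3-aroyl-2-aryl-2-(trifluoroacetamido)-2,3-dihydrobenzofuran N,O-aminal fused to the (R)-chroman (new centres as a mixture; not isolated) | O=C(c1c(O[Si](C)(C)C(C)(C)C)cc(OCc6ccccc6)cc1OCc6ccccc6)C1C(NC(=O)C(F)(F)F)(c2ccc(OCc6ccccc6)cc2)Oc2c(Br)c(OCc6ccccc6)c3c(c21)O[C@@H](c1ccc(OCc6ccccc6)cc1)CC3 | intermediate
20 | (2R,3S,2'R)-6'-bromo penta-O-benzyl ether of the target | O=C1c2c(OCc6ccccc6)cc(OCc6ccccc6)cc2O[C@@]3(c4ccc(OCc6ccccc6)cc4)Oc4c(Br)c(OCc6ccccc6)c5c(c4[C@@H]13)O[C@@H](c1ccc(OCc6ccccc6)cc1)CC5 | intermediate
21 | target, (2S,3S,2'R) | O=C1c2c(O)cc(O)cc2O[C@@]2(c3ccc(O)cc3)Oc3cc(O)c4c(c3[C@@H]12)O[C@@H](c1ccc(O)cc1)CC4 | target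

## Step count and least certain steps

Total: 15 steps. Longest linear sequence: 12 steps (steps 1–9, 13, 14, 15); the diketone branch (steps 10–12) joins at step 13.

Step 14 (key step). The most likely failure is loss of the C3 proton from the oxocarbenium ion, or base-type elimination of trifluoroacetamide from 19, running ahead of capture by the hindered silyl ether oxygen, which aromatises the furan. C-trifluoroacetylation and an unfavourable facial ratio are lesser risks. The fallback is built from established reaction types only, sets out from 17, returns at 20, and borrows the closure of Alternative 2. 17 is taken deliberately to the aromatic product under the usual conditions for this rearrangement (TFAA, CH2Cl2, 0 °C, then TFA, rt), giving the 3-aroyl-2-arylbenzofuran silyl ether F1. TBAF buffered with AcOH (THF, 0 °C) frees the ortho-hydroxyaryl ketone F2, and LiAlH4 (THF, −78 → −20 °C) reduces it to the (2-hydroxyaryl)(benzofuran-3-yl)carbinol F3. Gentle dehydration (PPTS cat., toluene, 40 °C) generates the ortho-quinone methide of ring A, whose oxa-6π closure should give the 2H-chromene ketal F4, from which the unwanted C2 epimer is removed by chromatography. Hydroboration–oxidation (BH3·THF, then NaBO3·4H2O) places hydrogen on C3 and hydroxyl on C4 by syn addition, and the strain-free cis ring fusion should direct the hydrogen to the face of ring B, giving the cis-fused alcohol F5. Dess–Martin periodinane buffered with NaHCO3 then returns 20, and any material with the wrong C3 configuration can converge on the cis fusion through the enol once C4 is a ketone.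

Step 13. The weakly nucleophilic aryloxyamine may condense slowly with the enolised diketone, with competition between the two carbonyl groups, loss of the silyl group, or premature acid-induced rearrangement. The fallback sets out from 1 (and uses 11), returns at 17, and also bypasses 15 and 16. 1 is dibenzylated (BnBr, K2CO3, DMF) to 2,4-bis(benzyloxy)-6-hydroxybenzaldehyde F6 and silylated (TBSCl, imidazole, DMF) to the silyl ether F7. Addition of the lithium acetylide of commercial 1-(benzyloxy)-4-ethynylbenzene (n-BuLi, THF, −78 °C, quench at −78 °C to forestall silyl migration) gives the propargylic alcohol F8, and MnO2 (CH2Cl2) the ynone F9. Conjugate addition of 11 to F9 (EtOH–THF, rt → 40 °C) can take place only at the alkyne carbon bearing the 4-benzyloxyphenyl group and gives 17 as its oxime/enamine tautomers.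

Step 12. Silylation may occur at the enol oxygen of the diketone instead of the hydrogen-bonded phenol, and 15 may close to its cyclic hemiketal or to the flavone under the basic conditions. The fallback inverts the order, sets out from 13 and returns at 16: silylation of 13 (TBSOTf, 2,6-lutidine, CH2Cl2) gives 1-[2,4-bis(benzyloxy)-6-(tert-butyldimethylsilyloxy)phenyl]ethan-1-one F10, which is C-aroylated with 14 under soft enolisation (MgBr2·OEt2, i-Pr2NEt, CH2Cl2).

Step 8. Ionisation of the activated 4-benzyloxybenzylic carbinol may erode the enantiomeric purity; elimination to the styrene and intermolecular alkylation at the para hydroxyl are further risks. The fallback makes C2' by hydrogenation instead of substitution, sets out from 7 and returns at 10. Deallylation of 7 (Pd(PPh3)4, morpholine, THF) gives the keto-diphenol F11, and acid-catalysed cyclodehydration (p-TsOH cat., toluene, 4 Å MS) gives the 2-aryl-4H-chromene F12. Asymmetric hydrogenation with a cationic iridium phosphinooxazoline catalyst such as [Ir(cod)(tBu-PHOX)][B(3,5-(CF3)2C6H3)4] (the ligand enantiomer that gives 2R; H2, CH2Cl2) then leads to 10.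

Step 15. The hydrogen bromide released may ionise the ketal before it is buffered, bromide may slow the debenzylation so that long exposure cleaves the C2'–O1' or ketal C–O bonds, and the ketone may be over-reduced. The fallback separates the two events, sets out from 20 and returns at 21: radical hydrodebromination ((Me3Si)3SiH, AIBN, toluene, 80 °C) gives the penta-O-benzyl ether F13 (identical with A4), and halide-free hydrogenolysis (H2, Pd(OH)2/C, EtOAc–MeOH, rt) gives 21.

## Further compounds

F1 | step 14 | [2,4-bis(benzyloxy)-6-(tert-butyldimethylsilyloxy)phenyl][(2R)-5-(benzyloxy)-2,8-bis[4-(benzyloxy)phenyl]-6-bromo-3,4-dihydro-2H-furo[2,3-h]chromen-9-yl]methanone | O=C(c1c(O[Si](C)(C)C(C)(C)C)cc(OCc6ccccc6)cc1OCc6ccccc6)c1c(-c2ccc(OCc6ccccc6)cc2)oc2c(Br)c(OCc6ccccc6)c3c(c12)O[C@@H](c1ccc(OCc6ccccc6)cc1)CC3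
F2 | step 14 | [2,4-bis(benzyloxy)-6-hydroxyphenyl][(2R)-5-(benzyloxy)-2,8-bis[4-(benzyloxy)phenyl]-6-bromo-3,4-dihydro-2H-furo[2,3-h]chromen-9-yl]methanone | O=C(c1c(O)cc(OCc6ccccc6)cc1OCc6ccccc6)c1c(-c2ccc(OCc6ccccc6)cc2)oc2c(Br)c(OCc6ccccc6)c3c(c12)O[C@@H](c1ccc(OCc6ccccc6)cc1)CC3
F3 | step 14 | [2,4-bis(benzyloxy)-6-hydroxyphenyl][(2R)-5-(benzyloxy)-2,8-bis[4-(benzyloxy)phenyl]-6-bromo-3,4-dihydro-2H-furo[2,3-h]chromen-9-yl]methanol (carbinol carbon as a mixture) | OC(c1c(O)cc(OCc6ccccc6)cc1OCc6ccccc6)c1c(-c2ccc(OCc6ccccc6)cc2)oc2c(Br)c(OCc6ccccc6)c3c(c12)O[C@@H](c1ccc(OCc6ccccc6)cc1)CC3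
F4 | step 14 | 6'-bromo penta-O-benzyl 4-deoxo-3,4-didehydro derivative of the target (2H-chromene ketal, C2 arranged as in 20) | c12c(OCc6ccccc6)cc(OCc6ccccc6)cc1O[C@@]3(c4ccc(OCc6ccccc6)cc4)Oc4c(Br)c(OCc6ccccc6)c5c(c4C3=C2)O[C@@H](c1ccc(OCc6ccccc6)cc1)CC5
F5 | step 14 | (2R,3S,4S,2'R)-C4 alcohol corresponding to 20 (hydroxyl cis to H3) | O[C@@H]1c2c(OCc6ccccc6)cc(OCc6ccccc6)cc2O[C@@]3(c4ccc(OCc6ccccc6)cc4)Oc4c(Br)c(OCc6ccccc6)c5c(c4[C@@H]13)O[C@@H](c1ccc(OCc6ccccc6)cc1)CC5
F6 | step 13 | 2,4-bis(benzyloxy)-6-hydroxybenzaldehyde | O=Cc1c(O)cc(OCc6ccccc6)cc1OCc6ccccc6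
F7 | step 13 | 2,4-bis(benzyloxy)-6-(tert-butyldimethylsilyloxy)benzaldehyde | O=Cc1c(O[Si](C)(C)C(C)(C)C)cc(OCc6ccccc6)cc1OCc6ccccc6
F8 | step 13 | 1-[2,4-bis(benzyloxy)-6-(tert-butyldimethylsilyloxy)phenyl]-3-[4-(benzyloxy)phenyl]prop-2-yn-1-ol (racemic) | OC(C#Cc1ccc(OCc6ccccc6)cc1)c1c(O[Si](C)(C)C(C)(C)C)cc(OCc6ccccc6)cc1OCc6ccccc6
F9 | step 13 | 1-[2,4-bis(benzyloxy)-6-(tert-butyldimethylsilyloxy)phenyl]-3-[4-(benzyloxy)phenyl]prop-2-yn-1-one | O=C(C#Cc1ccc(OCc6ccccc6)cc1)c1c(O[Si](C)(C)C(C)(C)C)cc(OCc6ccccc6)cc1OCc6ccccc6
F10 | step 12 | 1-[2,4-bis(benzyloxy)-6-(tert-butyldimethylsilyloxy)phenyl]ethan-1-one | CC(=O)c1c(O[Si](C)(C)C(C)(C)C)cc(OCc6ccccc6)cc1OCc6ccccc6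
F11 | step 8 | 3-[2-(benzyloxy)-3-bromo-4,6-dihydroxyphenyl]-1-[4-(benzyloxy)phenyl]propan-1-one | O=C(CCc1c(OCc6ccccc6)c(Br)c(O)cc1O)c1ccc(OCc6ccccc6)cc1
F12 | step 8 | 5-(benzyloxy)-2-[4-(benzyloxy)phenyl]-6-bromo-4H-chromen-7-ol | Oc1c(Br)c(OCc6ccccc6)c2c(c1)OC(c1ccc(OCc6ccccc6)cc1)=CC2
F13 | step 15 | (2S,3S,2'R)-penta-O-benzyl ether of the target | O=C1c2c(OCc6ccccc6)cc(OCc6ccccc6)cc2O[C@@]3(c4ccc(OCc6ccccc6)cc4)Oc4cc(OCc6ccccc6)c5c(c4[C@@H]13)O[C@@H](c1ccc(OCc6ccccc6)cc1)CC5
A1 | alternative 1 | (2R)-5-(benzyloxy)-2,8-bis[4-(benzyloxy)phenyl]-3,4-dihydro-2H-furo[2,3-h]chromene-9-carboxylic acid | OC(=O)c1c(-c2ccc(OCc6ccccc6)cc2)oc2cc(OCc6ccccc6)c3c(c12)O[C@@H](c1ccc(OCc6ccccc6)cc1)CC3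
A2 | alternative 1 | 3,5-bis(benzyloxy)-2-(trimethylsilyl)phenyl trifluoromethanesulfonate | C[Si](C)(C)c1c(OCc6ccccc6)cc(OCc6ccccc6)cc1OS(=O)(=O)C(F)(F)F
A3 | alternative 1 | [2,4-bis(benzyloxy)-6-hydroxyphenyl][(2R)-5-(benzyloxy)-2,8-bis[4-(benzyloxy)phenyl]-3,4-dihydro-2H-furo[2,3-h]chromen-9-yl]methanone | O=C(c1c(O)cc(OCc6ccccc6)cc1OCc6ccccc6)c1c(-c2ccc(OCc6ccccc6)cc2)oc2cc(OCc6ccccc6)c3c(c12)O[C@@H](c1ccc(OCc6ccccc6)cc1)CC3
A4 | alternative 1 | (2S,3S,2'R)-penta-O-benzyl ether of the target | O=C1c2c(OCc6ccccc6)cc(OCc6ccccc6)cc2O[C@@]3(c4ccc(OCc6ccccc6)cc4)Oc4cc(OCc6ccccc6)c5c(c4[C@@H]13)O[C@@H](c1ccc(OCc6ccccc6)cc1)CC5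
A5 | alternative 2 | [2,4-bis(benzyloxy)-6-hydroxyphenyl][(2R)-5-(benzyloxy)-2,8-bis[4-(benzyloxy)phenyl]-3,4-dihydro-2H-furo[2,3-h]chromen-9-yl]methanol (carbinol carbon as a mixture) | OC(c1c(O)cc(OCc6ccccc6)cc1OCc6ccccc6)c1c(-c2ccc(OCc6ccccc6)cc2)oc2cc(OCc6ccccc6)c3c(c12)O[C@@H](c1ccc(OCc6ccccc6)cc1)CC3
A6 | alternative 2 | penta-O-benzyl 4-deoxo-3,4-didehydro derivative of the target (2H-chromene ketal) | c12c(OCc6ccccc6)cc(OCc6ccccc6)cc1O[C@@]3(c4ccc(OCc6ccccc6)cc4)Oc4cc(OCc6ccccc6)c5c(c4C3=C2)O[C@@H](c1ccc(OCc6ccccc6)cc1)CC5
A7 | alternative 3 | (2R)-5-(benzyloxy)-2,8-bis[4-(benzyloxy)phenyl]-3,4-dihydro-2H-furo[2,3-h]chromene | c1c(-c2ccc(OCc6ccccc6)cc2)oc2cc(OCc6ccccc6)c3c(c12)O[C@@H](c1ccc(OCc6ccccc6)cc1)CC3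
A8 | alternative 3 | 5,7-bis(benzyloxy)-2,2-dimethyl-4H-1,3-benzodioxin-4-one | CC1(C)OC(=O)c2c(OCc6ccccc6)cc(OCc6ccccc6)cc2O1
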